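**Retrosynthetic overview**

1. The last bond is the C11'=C12' alkene: a Wittig reaction joins the ring A C15 phosphonium salt 17 to the C25 apo-aldehyde 31, which comes from the ring B C15 phosphonium salt 27 and the C10 dialdehyde 28 (C11=C12 Wittig).
2. The ring A enyne comes from a Sonogashira coupling (C8'–C9') of ring alkyne 12 with the (E)-enol triflate 14; the alkyne carbon C8' is added to nitrile 9 by reduction and one-carbon homologation.
3. Ring A, the only ring built in the route, is closed in step 4 from the acyclic keto acid 7 and the isopropylidene cyanophosphonate 3: a decarboxylative radical conjugate addition makes C1'–C2' and an intramolecular Horner–Wadsworth–Emmons olefination makes C5'=C6' in the same flask; C3' is bought with hemiester 4.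
4. Enabling feature: in ring A the tetrasubstituted C5'=C6' alkene lies between the quaternary gem-dimethyl carbon C1' and the methyl-bearing C5', C6' carries a carboxyl-level carbon (C7'), and the C3' carbinol is 1,3 to C5'. So C1'/C6'/C7' map onto an isopropylidene cyanophosphonate and C2'–C5' onto a 3-silyloxy-5-oxohexanoic acid whose carboxyl leaves as CO2.
5. Ring B is bought as β-cyclocitral; its trans-5,6-diol comes from a Sharpless epoxidation (temporary oxirane ring, step 12) and an inverting hydrolysis at C5 (step 13).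

Key step: step 4

Remark: carotenoid numbering is used for positions (ring A = C1'–C6' with the alkyne on C6', ring B = C1–C6 with the diol); TBS = tert-butyldimethylsilyl; the (R)-hemiester 4 is assumed to be purchasable in high enantiomeric purity.

**Route**

Step 1
Reactants: 1 acetone; 2 diethyl (cyanomethyl)phosphonate
Product: 3 diethyl (1-cyano-2-methylprop-1-en-1-yl)phosphonate
Conditions: TiCl4, N-methylmorpholine, THF, 0 °C to rt
Reagents that add atoms: none
Why: TiCl4/amine-mediated Knoevenagel condensation of an active methylene compound with a ketone; the new alkene carries two identical methyl groups, so there is no geometry to control.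

Step 2
Reactants: 4 (3R)-3-(TBSO)-5-methoxy-5-oxopentanoic acid
Product: 6 methyl (3R)-3-(TBSO)-5-oxohexanoate, via acid chloride 5 (not isolated)
Conditions: (COCl)2, DMF (cat.), CH2Cl2, 0 °C to rt; concentrate; MeMgBr, Fe(acac)3 (3 mol %), THF, −78 °C
Reagents that add atoms: methylmagnesium bromide, C[Mg]Br; oxalyl chloride, O=C(Cl)C(Cl)=O (chlorine of 5 only)
Why: acid chloride formation followed by iron-catalysed Grignard acylation should stop at the methyl ketone and leave the methyl ester and silyl ether untouched at −78 °C; the stereocenter is not involved.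

Step 3
Reactants: 6 methyl (3R)-3-(TBSO)-5-oxohexanoate
Product: 7 (3R)-3-(TBSO)-5-oxohexanoic acid
Conditions: Me3SnOH, 1,2-dichloroethane, 70 °C; then 5% aq. HCl wash
Reagents that add atoms: trimethyltin hydroxide, C[Sn](C)(C)O
Why: near-neutral methyl ester cleavage with Me3SnOH should avoid the β-elimination of the silyloxy group that aqueous hydroxide could cause.

Step 4
Reactants: 7 (3R)-3-(TBSO)-5-oxohexanoic acid; 3 diethyl (1-cyano-2-methylprop-1-en-1-yl)phosphonate
Product: 9 (4R)-4-(TBSO)-2,6,6-trimethylcyclohex-1-ene-1-carbonitrile, via conjugate adduct 8 (not isolated)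
Conditions: Ir[dF(CF3)ppy]2(dtbbpy)PF6 (2 mol %), Cs2CO3 (1.2 equiv), 3 (2.5 equiv), degassed DMF, 450 nm LEDs, 25 °C; then dark, 40 °C, same flask
Reagents that add atoms: none
Why: Proposed new method: photoexcited trivalent iridium should oxidise the cesium carboxylate of 7, loss of CO2 gives a primary alkyl radical, and this adds to the dimethyl-substituted carbon of 3 because the adduct radical is captodatively stabilised by the nitrile and phosphoryl groups; divalent iridium then reduces that radical to the carbanion of 8, which closes onto the methyl ketone by intramolecular Horner–Wadsworth–Emmons olefination. The closest known reaction types are the decarboxylative photoredox Giese addition with radical–polar crossover (isopropylidenemalononitrile is an established trap for alkyl radicals at its dimethyl carbon) and the Michael-initiated intramolecular Horner–Wadsworth–Emmons cyclohexene annulation. The six-membered ring closes in a 6-(enolexo)-exo-trig mode, and syn-elimination of diethyl phosphate inside the ring gives the tetrasubstituted alkene without any geometry question. No new stereocenter survives: the phosphonate carbon of 8 becomes sp2, and the silyloxy carbon bought with 4 is not touched. The step needs chemoselectivity for radical addition over 1,5-hydrogen transfer or dimerisation and for olefination over base-induced loss of the β-silyloxy group; the excess of the doubly activated acceptor, the absence of a hydrogen-atom donor, the mild carbonate base and the fast intramolecular olefination are meant to secure this.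

Step 5
Reactants: 9 (4R)-4-(TBSO)-2,6,6-trimethylcyclohex-1-ene-1-carbonitrile
Product: 11 (4R)-4-(TBSO)-2,6,6-trimethylcyclohex-1-ene-1-carbaldehyde, via N-aluminated aldimine 10 (not isolated)
Conditions: i-Bu2AlH, toluene, −78 to −40 °C; then aq. potassium sodium tartrate, rt
Reagents that add atoms: water, O
Why: partial reduction of a nitrile with i-Bu2AlH stops at the aluminated aldimine, which is hydrolysed to the aldehyde under buffered work-up that should spare the allylically activated silyloxy group.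

Step 6
Reactants: 11 (4R)-4-(TBSO)-2,6,6-trimethylcyclohex-1-ene-1-carbaldehyde
Product: 12 tert-butyl{[(1R)-4-ethynyl-3,5,5-trimethylcyclohex-3-en-1-yl]oxy}dimethylsilane
Conditions: Me3SiCHN2, LiN(i-Pr)2, THF, −78 °C; then 11, −78 °C to rt; H2O quench
Reagents that add atoms: (trimethylsilyl)diazomethane, C[Si](C)(C)C=[N+]=[N-]
Why: Colvin rearrangement: addition of lithiated trimethylsilyldiazomethane, Peterson elimination and 1,2-hydrogen shift of the alkylidene carbene should give the terminal alkyne at low temperature, where the hindered enal is not deprotonated at its γ-positions.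

Step 7
Reactants: 13 ethyl acetoacetate
Product: 14 ethyl (2E)-3-{[(trifluoromethyl)sulfonyl]oxy}but-2-enoate
Conditions: Tf2O, aq. Me4NOH, hexanes, 5 °C
Reagents that add atoms: triflic anhydride, O=S(=O)(OS(=O)(=O)C(F)(F)F)C(F)(F)F
Why: enol triflation of a β-keto ester through the non-chelated tetramethylammonium enolate should give the E triflate (a lithium base would give the chelated Z isomer).

Step 8
Reactants: 12 tert-butyl{[(1R)-4-ethynyl-3,5,5-trimethylcyclohex-3-en-1-yl]oxy}dimethylsilane; 14 ethyl (2E)-3-{[(trifluoromethyl)sulfonyl]oxy}but-2-enoate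
Product: 15 ethyl (2E)-5-[(4R)-4-(TBSO)-2,6,6-trimethylcyclohex-1-en-1-yl]-3-methylpent-2-en-4-ynoate
Conditions: Pd(PPh3)4 (5 mol %), CuI (10 mol %), i-Pr2NH, THF, rt
Reagents that add atoms: none
Why: Sonogashira coupling of a terminal alkyne with an electron-poor enol triflate proceeds with retention, so the 9'E geometry is fixed by the triflate.

Step 9
Reactants: 15 ethyl (2E)-5-[(4R)-4-(TBSO)-2,6,6-trimethylcyclohex-1-en-1-yl]-3-methylpent-2-en-4-ynoate
Product: 16 (2E)-5-[(4R)-4-(TBSO)-2,6,6-trimethylcyclohex-1-en-1-yl]-3-methylpent-2-en-4-yn-1-ol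
Conditions: i-Bu2AlH, CH2Cl2, −78 °C
Reagents that add atoms: none
Why: 1,2-reduction of the conjugated ester to the allylic alcohol with i-Bu2AlH leaves the enyne and its geometry unchanged.

Step 10
Reactants: 16 (2E)-5-[(4R)-4-(TBSO)-2,6,6-trimethylcyclohex-1-en-1-yl]-3-methylpent-2-en-4-yn-1-ol
Product: 17 {(2E)-5-[(4R)-4-hydroxy-2,6,6-trimethylcyclohex-1-en-1-yl]-3-methylpent-2-en-4-yn-1-yl}triphenylphosphonium bromide
Conditions: PPh3, 48% aq. HBr, MeOH, 0 °C to rt
Reagents that add atoms: triphenylphosphine, c1ccc(cc1)P(c1ccccc1)c1ccccc1; hydrogen bromide, Br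
Why: classical acid-mediated conversion of a primary allylic alcohol into its triphenylphosphonium bromide; the methanolic HBr should also cleave the secondary TBS ether, so the free-hydroxy salt is obtained in one step.

Step 11
Reactants: 18 β-cyclocitral (2,6,6-trimethylcyclohex-1-ene-1-carbaldehyde)
Product: 19 β-cyclogeraniol ((2,6,6-trimethylcyclohex-1-en-1-yl)methanol)
Conditions: NaBH4, MeOH, 0 °C
Reagents that add atoms: none
Why: 1,2-reduction of a hindered enal with borohydride gives the allylic alcohol needed for directed epoxidation.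

Step 12
Reactants: 19 β-cyclogeraniol
Product: 20 [(1S,6S)-2,2,6-trimethyl-7-oxabicyclo[4.1.0]heptan-1-yl]methanol
Conditions: Ti(OiPr)4 (10 mol %), L-(+)-diethyl tartrate (12 mol %), t-BuOOH, 4 Å molecular sieves, CH2Cl2, −20 °C
Reagents that add atoms: tert-butyl hydroperoxide, CC(C)(C)OO
Why: Sharpless asymmetric epoxidation of the tetrasubstituted allylic alcohol; with L-(+)-tartrate the oxygen should be delivered to the face that gives the (1S,6S) epoxy alcohol, so C5 and C6 are set together by the reagent.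

Step 13
Reactants: 20 [(1S,6S)-2,2,6-trimethyl-7-oxabicyclo[4.1.0]heptan-1-yl]methanol
Product: 21 (1S,2R)-1-(hydroxymethyl)-2,6,6-trimethylcyclohexane-1,2-diol
Conditions: HClO4 (cat.), THF/H2O, 0 °C to rt
Reagents that add atoms: water, O
Why: acid-catalysed hydrolysis of a 2,3-epoxy alcohol: water should open the protonated oxirane at C5 (tertiary, remote from the electron-withdrawing CH2OH and not shielded by the gem-dimethyl carbon) with inversion while C6 keeps its oxygen, which gives the trans-diol that is (5R,6R) in the target.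

Step 14
Reactants: 21 (1S,2R)-1-(hydroxymethyl)-2,6,6-trimethylcyclohexane-1,2-diol
Product: 22 (1R,2R)-1,2-dihydroxy-2,6,6-trimethylcyclohexane-1-carbaldehyde
Conditions: TEMPO (5 mol %), KBr (10 mol %), NaOCl, aq. NaHCO3, CH2Cl2, 0 °C
Reagents that add atoms: none
Why: TEMPO/hypochlorite oxidation is selective for the primary alcohol; the two tertiary hydroxyls cannot be oxidised and the α-carbon is quaternary, so it cannot epimerise.

Step 15
Reactants: 22 (1R,2R)-1,2-dihydroxy-2,6,6-trimethylcyclohexane-1-carbaldehyde; 23 ethyl (2E)-4-(diethoxyphosphoryl)-3-methylbut-2-enoate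
Product: 24 ethyl (2E,4E)-5-[(1R,2R)-1,2-dihydroxy-2,6,6-trimethylcyclohexyl]-3-methylpenta-2,4-dienoate
Conditions: 23, LiN(SiMe3)2, THF, −78 °C; then 22, −78 to 0 °C
Reagents that add atoms: none
Why: Horner–Wadsworth–Emmons olefination with the vinylogous phosphonate anion should give the E alkene at C7=C8 and mainly the 9E dienoate; the tertiary hydroxyls are not acidic enough to quench the anion.

Step 16
Reactants: 24 ethyl (2E,4E)-5-[(1R,2R)-1,2-dihydroxy-2,6,6-trimethylcyclohexyl]-3-methylpenta-2,4-dienoate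
Product: 25 (1R,2R)-1-[(1E,3E)-5-hydroxy-3-methylpenta-1,3-dien-1-yl]-2,6,6-trimethylcyclohexane-1,2-diol
Conditions: i-Bu2AlH (excess), CH2Cl2, −78 to 0 °C
Reagents that add atoms: none
Why: 1,2-reduction of the dienoate to the primary allylic alcohol; the free tertiary alcohols only consume extra hydride.

Step 17
Reactants: 25 (1R,2R)-1-[(1E,3E)-5-hydroxy-3-methylpenta-1,3-dien-1-yl]-2,6,6-trimethylcyclohexane-1,2-diol
Product: 27 {(2E,4E)-5-[(1R,2R)-1,2-dihydroxy-2,6,6-trimethylcyclohexyl]-3-methylpenta-2,4-dien-1-yl}triphenylphosphonium bromide, via allylic bromide 26 (not isolated)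
Conditions: CBr4, PPh3, CH2Cl2, −20 °C; then PPh3, MeCN, rt
Reagents that add atoms: triphenylphosphine, c1ccc(cc1)P(c1ccccc1)c1ccccc1; carbon tetrabromide, BrC(Br)(Br)Br
Why: Appel bromination activates only the primary allylic alcohol under neutral conditions, so the acid-labile tertiary allylic C6 hydroxyl is not ionised, and the bromide is then displaced by PPh3 in an SN2 reaction.

Step 18
Reactants: 27 ring B C15 phosphonium bromide; 28 (2E,4E,6E)-2,7-dimethylocta-2,4,6-trienedial
Product: 31 (2E,4E,6E,8E,10E,12E)-13-[(1R,2R)-1,2-dihydroxy-2,6,6-trimethylcyclohexyl]-2,7,11-trimethyltrideca-2,4,6,8,10,12-hexaenal, via ylide 29 (not isolated), via 11Z isomer 30 (not isolated)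
Conditions: NaOMe, MeOH/CH2Cl2, 28 in excess, 0 °C to rt; then crude product in EtOH, 70 °C
Reagents that add atoms: none
Why: Wittig olefination of the polyenyl ylide with an excess of the symmetrical dialdehyde should give mono-condensation, and the sterically hindered 11Z isomer formed alongside should relax to E on gentle heating.

Step 19
Reactants: 17 ring A C15 phosphonium bromide; 31 C25 apo-aldehyde
Product: 34 (3'R,5R,6R)-7',8'-didehydro-5,6-dihydro-β,β-carotene-3',5,6-triol (all-E), via ylide 32 (not isolated), via 11'Z isomer 33 (not isolated)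
Conditions: NaOMe, MeOH/CH2Cl2, rt; then EtOAc, 60 °C, dark; crystallisation
Reagents that add atoms: none
Why: Wittig olefination of the acetylenic C15 ylide with the polyenal tolerates the free hydroxyls, and the hindered 11'Z isomer should isomerise thermally to the all-E polyene while the 9'E enyne geometry set in step 8 is kept by short, mild heating.

**Compound list**

1 | acetone | CC(C)=O | starting material
2 | diethyl (cyanomethyl)phosphonate | CCOP(=O)(CC#N)OCC | starting material
3 | diethyl (1-cyano-2-methylprop-1-en-1-yl)phosphonate | CCOP(=O)(OCC)C(C#N)=C(C)C | intermediate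
4 | (3R)-3-(TBSO)-5-methoxy-5-oxopentanoic acid | COC(=O)C[C@H](O[Si](C)(C)C(C)(C)C)CC(=O)O | starting material
5 | methyl (3S)-3-(TBSO)-5-chloro-5-oxopentanoate | COC(=O)C[C@H](O[Si](C)(C)C(C)(C)C)CC(=O)Cl | intermediate (not isolated)
6 | methyl (3R)-3-(TBSO)-5-oxohexanoate | COC(=O)C[C@H](O[Si](C)(C)C(C)(C)C)CC(C)=O | intermediate
7 | (3R)-3-(TBSO)-5-oxohexanoic acid | OC(=O)C[C@H](O[Si](C)(C)C(C)(C)C)CC(C)=O | intermediate
8 | diethyl [(4S)-4-(TBSO)-1-cyano-2,2-dimethyl-6-oxoheptyl]phosphonate (formed as its cesium carbanion, mixture at C1) | CCOP(=O)(OCC)C(C#N)C(C)(C)C[C@H](O[Si](C)(C)C(C)(C)C)CC(C)=O | intermediate (not isolated)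
9 | (4R)-4-(TBSO)-2,6,6-trimethylcyclohex-1-ene-1-carbonitrile | CC1=C(C#N)C(C)(C)C[C@H](O[Si](C)(C)C(C)(C)C)C1 | intermediate
10 | N-(diisobutylalumino) aldimine of 11 | CC1=C(C=N[Al](CC(C)C)CC(C)C)C(C)(C)C[C@H](O[Si](C)(C)C(C)(C)C)C1 | intermediate (not isolated)
11 | (4R)-4-(TBSO)-2,6,6-trimethylcyclohex-1-ene-1-carbaldehyde | CC1=C(C=O)C(C)(C)C[C@H](O[Si](C)(C)C(C)(C)C)C1 | intermediate
12 | tert-butyl{[(1R)-4-ethynyl-3,5,5-trimethylcyclohex-3-en-1-yl]oxy}dimethylsilane | CC1=C(C#C)C(C)(C)C[C@H](O[Si](C)(C)C(C)(C)C)C1 | intermediate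
13 | ethyl acetoacetate | CCOC(=O)CC(C)=O | starting material
14 | ethyl (2E)-3-{[(trifluoromethyl)sulfonyl]oxy}but-2-enoate | CCOC(=O)/C=C(\C)OS(=O)(=O)C(F)(F)F | intermediate
15 | ethyl (2E)-5-[(4R)-4-(TBSO)-2,6,6-trimethylcyclohex-1-en-1-yl]-3-methylpent-2-en-4-ynoate | CC1=C(C#C/C(C)=C/C(=O)OCC)C(C)(C)C[C@H](O[Si](C)(C)C(C)(C)C)C1 | intermediate
16 | (2E)-5-[(4R)-4-(TBSO)-2,6,6-trimethylcyclohex-1-en-1-yl]-3-methylpent-2-en-4-yn-1-ol | CC1=C(C#C/C(C)=C/CO)C(C)(C)C[C@H](O[Si](C)(C)C(C)(C)C)C1 | intermediate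
17 | {(2E)-5-[(4R)-4-hydroxy-2,6,6-trimethylcyclohex-1-en-1-yl]-3-methylpent-2-en-4-yn-1-yl}triphenylphosphonium bromide | CC1=C(C#C/C(C)=C/C[P+](c2ccccc2)(c2ccccc2)c2ccccc2)C(C)(C)C[C@H](O)C1.[Br-] | intermediate
18 | β-cyclocitral | CC1=C(C=O)C(C)(C)CCC1 | starting material
19 | β-cyclogeraniol | CC1=C(CO)C(C)(C)CCC1 | intermediate
20 | [(1S,6S)-2,2,6-trimethyl-7-oxabicyclo[4.1.0]heptan-1-yl]methanol | CC1(C)CCC[C@]2(C)O[C@]12CO | intermediate
21 | (1S,2R)-1-(hydroxymethyl)-2,6,6-trimethylcyclohexane-1,2-diol (trans-diol) | OC[C@@]1(O)C(C)(C)CCC[C@@]1(C)O | intermediate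
22 | (1R,2R)-1,2-dihydroxy-2,6,6-trimethylcyclohexane-1-carbaldehyde | O=C[C@@]1(O)C(C)(C)CCC[C@@]1(C)O | intermediate
23 | ethyl (2E)-4-(diethoxyphosphoryl)-3-methylbut-2-enoate | CCOC(=O)/C=C(\C)CP(=O)(OCC)OCC | starting material
24 | ethyl (2E,4E)-5-[(1R,2R)-1,2-dihydroxy-2,6,6-trimethylcyclohexyl]-3-methylpenta-2,4-dienoate | CCOC(=O)/C=C(C)/C=C/[C@@]1(O)C(C)(C)CCC[C@@]1(C)O | intermediate
25 | (1R,2R)-1-[(1E,3E)-5-hydroxy-3-methylpenta-1,3-dien-1-yl]-2,6,6-trimethylcyclohexane-1,2-diol | OC/C=C(C)/C=C/[C@@]1(O)C(C)(C)CCC[C@@]1(C)O | intermediate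
26 | (1R,2R)-1-[(1E,3E)-5-bromo-3-methylpenta-1,3-dien-1-yl]-2,6,6-trimethylcyclohexane-1,2-diol | BrC/C=C(C)/C=C/[C@@]1(O)C(C)(C)CCC[C@@]1(C)O | intermediate (not isolated)
27 | {(2E,4E)-5-[(1R,2R)-1,2-dihydroxy-2,6,6-trimethylcyclohexyl]-3-methylpenta-2,4-dien-1-yl}triphenylphosphonium bromide | [Br-].C(/C=C(C)/C=C/[C@@]1(O)C(C)(C)CCC[C@@]1(C)O)[P+](c1ccccc1)(c1ccccc1)c1ccccc1 | intermediate
28 | (2E,4E,6E)-2,7-dimethylocta-2,4,6-trienedial | O=C/C(C)=C/C=C/C=C(C)/C=O | starting material
29 | triphenylphosphonium ylide of 27 | C(/C=C(C)/C=C/[C@@]1(O)C(C)(C)CCC[C@@]1(C)O)=P(c1ccccc1)(c1ccccc1)c1ccccc1 | intermediate (not isolated)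
30 | 11Z (chain 8Z) isomer of 31 | O=C/C(C)=C/C=C/C=C(C)/C=C\C=C(C)\C=C\[C@@]1(O)C(C)(C)CCC[C@@]1(C)O | intermediate (not isolated)
31 | (2E,4E,6E,8E,10E,12E)-13-[(1R,2R)-1,2-dihydroxy-2,6,6-trimethylcyclohexyl]-2,7,11-trimethyltrideca-2,4,6,8,10,12-hexaenal | O=C/C(C)=C/C=C/C=C(C)/C=C/C=C(C)/C=C/[C@@]1(O)C(C)(C)CCC[C@@]1(C)O | intermediate
32 | triphenylphosphonium ylide of 17 | CC1=C(C#C/C(C)=C/C=P(c2ccccc2)(c2ccccc2)c2ccccc2)C(C)(C)C[C@H](O)C1 | intermediate (not isolated)
33 | 11'Z isomer of 34 | CC1=C(C#C/C(C)=C/C=C\C(C)=C\C=C\C=C(C)\C=C\C=C(C)\C=C\[C@@]2(O)C(C)(C)CCC[C@@]2(C)O)C(C)(C)C[C@H](O)C1 | intermediate (not isolated)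
34 | (3'R,5R,6R)-7',8'-didehydro-5,6-dihydro-β,β-carotene-3',5,6-triol, all-E | CC1=C(C#C/C(C)=C/C=C/C(C)=C/C=C/C=C(C)/C=C/C=C(C)/C=C/[C@@]2(O)C(C)(C)CCC[C@@]2(C)O)C(C)(C)C[C@H](O)C1 | target

**Step count and risks**

Total step count: 19 (steps 1 and 7 prepare the two coupling reagents 3 and 14).
Longest linear sequence: 9 steps (from 4 through steps 2, 3, 4, 5, 6, 8, 9, 10 and 19; the ring B branch from 18 through steps 11 to 19 is equally long).

Steps most likely to fail:

Step 4 (proposed new method). The primary radical may abstract hydrogen intramolecularly, dimerise or be reduced faster than it adds to the fully substituted acceptor carbon of 3, or the β-silyloxy group may be eliminated during the basic olefination stage. The fallback uses known polar chemistry, sets out from 7 and comes back at 11. Iododecarboxylation of 7 (PhI(OAc)2, I2, light) would give (4R)-4-(TBSO)-5-iodopentan-2-one F1. Ketalisation with ethylene glycol and PPTS would give tert-butyl{[(2R)-1-iodo-3-(2-methyl-1,3-dioxolan-2-yl)propan-2-yl]oxy}dimethylsilane F2. Alkylation of lithiated isobutyraldehyde N-cyclohexylimine with F2 (THF, DMPU) and buffered hydrolysis would make the quaternary carbon by SN2 and give (4S)-4-(TBSO)-2,2-dimethyl-5-(2-methyl-1,3-dioxolan-2-yl)pentanal F3. Wittig methoxymethylenation with Ph3P=CHOMe would give the homologous enol ether F4. Aqueous oxalic acid would unmask (5S)-5-(TBSO)-3,3-dimethyl-7-oxooctanal F5. Piperidinium acetate would then effect the intramolecular aldol condensation of the aldehyde enamine onto the methyl ketone and deliver 11.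

Step 15. The aldehyde of 22 sits on a fully substituted carbon between two quaternary centres and carries a free α-hydroxyl, so slow addition, α-ketol rearrangement or hydrate formation may outrun the olefination. The fallback sets out from 20 and comes back at 24. Parikh–Doering oxidation of 20 (SO3·pyridine, DMSO, i-Pr2NEt) would give (1R,6S)-2,2,6-trimethyl-7-oxabicyclo[4.1.0]heptane-1-carbaldehyde F6. The same olefination with 23 on this smaller, non-hydroxylic aldehyde would give ethyl (2E,4E)-3-methyl-5-[(1R,6S)-2,2,6-trimethyl-7-oxabicyclo[4.1.0]heptan-1-yl]penta-2,4-dienoate F7. Only then would the oxirane be opened with dilute aqueous HClO4 in THF; the electron-poor dienoate disfavours ionisation at C6, so water should again enter at C5 with inversion and give 24.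

Step 10. Ionisation of the allylic alcohol under HBr may scramble the 9'E geometry, add HBr across the enyne or leave the silyl ether partly intact, which would give a mixture of salts. The fallback sets out from 16 and comes back at 34. Neutral Appel bromination of 16 (CBr4, PPh3) would give tert-butyl{[(1R)-4-[(3E)-5-bromo-3-methylpent-3-en-1-yn-1-yl]-3,5,5-trimethylcyclohex-3-en-1-yl]oxy}dimethylsilane F8. An Arbuzov reaction with P(OEt)3 would give the corresponding diethyl allylphosphonate F9. Horner–Wadsworth–Emmons coupling of F9 with 31 (NaH, THF) would give the 3'-O-TBS ether of the target F10, and desilylation with Bu4NF would give 34.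

Further compounds
F1 | step 4 | (4R)-4-(TBSO)-5-iodopentan-2-one | IC[C@H](O[Si](C)(C)C(C)(C)C)CC(C)=O
F2 | step 4 | tert-butyl{[(2R)-1-iodo-3-(2-methyl-1,3-dioxolan-2-yl)propan-2-yl]oxy}dimethylsilane | IC[C@H](O[Si](C)(C)C(C)(C)C)CC1(C)OCCO1
F3 | step 4 | (4S)-4-(TBSO)-2,2-dimethyl-5-(2-methyl-1,3-dioxolan-2-yl)pentanal | O=CC(C)(C)C[C@H](O[Si](C)(C)C(C)(C)C)CC1(C)OCCO1
F4 | step 4 | methyl enol ether of the one-carbon homologue of F3 (E/Z mixture) | COC=CC(C)(C)C[C@H](O[Si](C)(C)C(C)(C)C)CC1(C)OCCO1
F5 | step 4 | (5S)-5-(TBSO)-3,3-dimethyl-7-oxooctanal | O=CCC(C)(C)C[C@H](O[Si](C)(C)C(C)(C)C)CC(C)=O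
F6 | step 15 | (1R,6S)-2,2,6-trimethyl-7-oxabicyclo[4.1.0]heptane-1-carbaldehyde | CC1(C)CCC[C@]2(C)O[C@]12C=O
F7 | step 15 | ethyl (2E,4E)-3-methyl-5-[(1R,6S)-2,2,6-trimethyl-7-oxabicyclo[4.1.0]heptan-1-yl]penta-2,4-dienoate | CCOC(=O)/C=C(C)/C=C/[C@]12O[C@@]1(C)CCCC2(C)C
F8 | step 10 | tert-butyl{[(1R)-4-[(3E)-5-bromo-3-methylpent-3-en-1-yn-1-yl]-3,5,5-trimethylcyclohex-3-en-1-yl]oxy}dimethylsilane | CC1=C(C#C/C(C)=C/CBr)C(C)(C)C[C@H](O[Si](C)(C)C(C)(C)C)C1
F9 | step 10 | diethyl {(2E)-5-[(4R)-4-(TBSO)-2,6,6-trimethylcyclohex-1-en-1-yl]-3-methylpent-2-en-4-yn-1-yl}phosphonate | CC1=C(C#C/C(C)=C/CP(=O)(OCC)OCC)C(C)(C)C[C@H](O[Si](C)(C)C(C)(C)C)C1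
F10 | step 10 | 3'-O-TBS ether of 34 | CC1=C(C#C/C(C)=C/C=C/C(C)=C/C=C/C=C(C)/C=C/C=C(C)/C=C/[C@@]2(O)C(C)(C)CCC[C@@]2(C)O)C(C)(C)C[C@H](O[Si](C)(C)C(C)(C)C)C1
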